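Everything rests on cutting the cyclohexene ring at C5=C6, its lone double bond. That bond is flanked by the tertiary carbinol carbon C1 and the secondary carbinol carbon C4. The opened ring is therefore an octa-1,7-diene carrying a vinyl group on each of these two carbinols. Ring-closing metathesis joins the vinyl groups, expels ethene and delivers the carbocycle in one operation without touching a stereocentre. The precursor is the open-chain 1,2,4-triol with PMB ethers on O3 and O7. C2–C4 are sugar carbons C4–C2 of D-glucose, and C1 is fixed earlier by chelate-controlled addition to a furanosyl vinyl ketone. A PMB-to-benzoate exchange finishes the route.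

Key step: step 9

Remark: sugar locants are used for the furanoses 1–15 and target locants (C1–C7, O1–O7) from 18 onward; read from the SMILES string the target is (1S,2S,3R,4S) in that numbering, and this enantiomer maps onto the D-series sugar.

Step 1
Reactants: 1 1,2:5,6-di-O-isopropylidene-α-D-glucofuranose; 2 4-methoxybenzyl chloride
Product: 3 1,2:5,6-di-O-isopropylidene-3-O-(4-methoxybenzyl)-α-D-glucofuranose
Conditions: NaH, PMBCl, Bu4NI (cat.), DMF, 0 °C → rt
Reagents that add atoms: 4-methoxybenzyl chloride, COc1ccc(CCl)cc1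
Why: Williamson etherification of the only free hydroxyl (sugar O3, the future O3), so no regiochemical question arises, and sugar C2–C4 already carry the configurations of target C4–C2.

Step 2
Reactants: 3 1,2:5,6-di-O-isopropylidene-3-O-(4-methoxybenzyl)-α-D-glucofuranose
Product: 5 1,2-O-isopropylidene-3-O-(4-methoxybenzyl)-α-D-xylo-pentodialdo-1,4-furanose, via 5,6-diol 4 (not isolated)
Conditions: H5IO6, EtOAc, rt
Reagents that add atoms: none
Why: Periodic acid first hydrolyses the more labile terminal 5,6-acetonide and then carries out Malaprade glycol cleavage of the liberated diol, which excises sugar C6 while the fused 1,2-acetonide and the PMB ether persist and avoids any O3/O5 differentiation on a pentose.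

Step 3
Reactants: 5 1,2-O-isopropylidene-3-O-(4-methoxybenzyl)-α-D-xylo-pentodialdo-1,4-furanose; 6 vinylmagnesium bromide
Product: 7 6,7-dideoxy-1,2-O-isopropylidene-3-O-(4-methoxybenzyl)-hept-6-eno-1,4-furanose (α-D-gluco/β-L-ido mixture of C5 epimers)
Conditions: CH2=CHMgBr, THF, −78 → 0 °C
Reagents that add atoms: vinylmagnesium bromide, C=C[Mg]Br
Why: Grignard 1,2-addition to the aldehyde installs the future C6 vinyl group, and the new carbinol centre needs no control because step 4 erases it.

Step 4
Reactants: 7 6,7-dideoxy-1,2-O-isopropylidene-3-O-(4-methoxybenzyl)-hept-6-eno-1,4-furanose (C5 epimers)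
Product: 8 6,7-dideoxy-1,2-O-isopropylidene-3-O-(4-methoxybenzyl)-α-D-xylo-hept-6-eno-1,4-furanos-5-ulose (vinyl ketone)
Conditions: Dess–Martin periodinane, CH2Cl2, 0 °C → rt
Reagents that add atoms: none
Why: Dess–Martin oxidation runs under neutral to slightly acidic conditions, so both epimers converge on one vinyl ketone without the base-induced epimerisation at sugar C4 or β-elimination of the O3 ether that amine-containing oxidations could trigger.

Step 5
Reactants: 9 4-methoxybenzyl alcohol; 10 tributyl(iodomethyl)stannane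
Product: 11 tributyl{[(4-methoxybenzyl)oxy]methyl}stannane
Conditions: NaH, THF/DMF, 0 °C; then Bu3SnCH2I, rt
Reagents that add atoms: tributyl(iodomethyl)stannane, CCCC[Sn](CI)(CCCC)CCCC
Why: Williamson etherification by SN2 displacement of the unhindered primary iodide with the sodium alkoxide, the standard access to α-alkoxymethylstannanes.

Step 6
Reactants: 8 vinyl ketone; 11 tributyl{[(4-methoxybenzyl)oxy]methyl}stannane
Product: 14 (5S)-6,7-dideoxy-1,2-O-isopropylidene-3-O-(4-methoxybenzyl)-5-C-{[(4-methoxybenzyl)oxy]methyl}-α-D-gluco-hept-6-eno-1,4-furanose, via alkoxymethyllithium 12 (not isolated), via alkoxymethylmagnesium bromide 13 (not isolated)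
Conditions: 11, n-BuLi, THF, −78 °C; MgBr2·OEt2, −78 °C; then 8 in Et2O, −78 → −40 °C
Reagents that add atoms: tributyl{[(4-methoxybenzyl)oxy]methyl}stannane, CCCC[Sn](CCCC)(CCCC)COCc1ccc(OC)cc1
Why: Tin–lithium exchange and transmetallation give an α-alkoxymethyl Grignard reagent that adds 1,2 to the ketone held in a five-membered Mg chelate between the carbonyl oxygen and the furanose ring oxygen (Cram chelate model), so the nucleophile enters from the H-4 side, away from C3 and its cis-disposed PMB ether, and places CH2OPMB, OH and vinyl in the (5S) arrangement that becomes C1 of the target.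

Step 7
Reactants: 14 tertiary carbinol acetonide
Product: 15 (5S)-6,7-dideoxy-3-O-(4-methoxybenzyl)-5-C-{[(4-methoxybenzyl)oxy]methyl}-D-gluco-hept-6-eno-1,4-furanose (anomer mixture)
Conditions: AcOH/H2O 4:1, 80 °C
Reagents that add atoms: none
Why: Acid-catalysed acetal hydrolysis in aqueous acetic acid, a medium able to open the fused 1,2-O-isopropylidene ring on heating but too weakly acidic to ionise the PMB ethers or the tertiary allylic alcohol, whose cation would be destabilised by the neighbouring C–O bonds.

Step 8
Reactants: 15 lactol; 16 methyltriphenylphosphonium bromide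
Product: 18 (3S,4S,5R,6S)-5-[(4-methoxybenzyl)oxy]-3-{[(4-methoxybenzyl)oxy]methyl}octa-1,7-diene-3,4,6-triol, via methylenetriphenylphosphorane 17 (not isolated)
Conditions: Ph3PCH3Br, KOtBu (excess), THF, 0 °C; then 15, 0 °C → rt
Reagents that add atoms: methyltriphenylphosphonium bromide, C[P+](c1ccccc1)(c1ccccc1)c1ccccc1.[Br-]
Why: Wittig methylenation of the hydroxy-aldehyde tautomer of the lactol with excess ylide (which also deprotonates the hydroxyls) turns sugar C1 into the vinyl carbon C5 and frees the ring oxygen as O2–H, while the alkoxide next to the aldehyde disfavours enolisation so that C4 keeps its configuration.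

Step 9
Reactants: 18 diene triol
Product: 19 (1S,2S,3R,4S)-3-[(4-methoxybenzyl)oxy]-1-{[(4-methoxybenzyl)oxy]methyl}cyclohex-5-ene-1,2,4-triol
Conditions: second-generation Grubbs catalyst RuCl2(=CHPh)(PCy3)(H2IMes) (5 mol %), 1,4-benzoquinone (10 mol %), CH2Cl2 (2 mM), 40 °C, Ar purge
Reagents that add atoms: none
Why: The benzylidene complex should first exchange with the unhindered vinyl group on the secondary carbinol C4, and the resulting alkylidene then engages the vinyl group on C1 intramolecularly by [2+2] cycloaddition and cycloreversion through a ruthenacyclobutane, which releases ethene and forms C5=C6. This is ordinary ring-closing olefin metathesis of a sugar-derived octa-1,7-diene, the established entry to polyhydroxylated cyclohexenes. The single ring closes as a six-membered carbocycle by union of the inner carbons of two monosubstituted alkenes, so the new alkene is necessarily endocyclic and cis. No stereocentre is created or disturbed, since C1–C4 are sp3 carbinol carbons outside the reacting π bonds. The step needs cyclisation to outrun dimerisation through the C4 vinyl group and Ru–H-mediated isomerisation of the C4 allylic alcohol, which high dilution, removal of ethene, the quinone additive and the entropically favoured six-ring closure should secure. The free allylic hydroxyls are tolerated by the catalyst and are expected to speed alkylidene transfer, which helps at the crowded C1 terminus.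

Step 10
Reactants: 19 cyclohexenetriol; 20 triethylsilyl trifluoromethanesulfonate
Product: 21 (1S,2S,3R,4S)-3-O-PMB-7-O-PMB-1,2,4-tris-O-(triethylsilyl)cyclohexene
Conditions: TESOTf (excess), 2,6-lutidine, CH2Cl2, −78 → 0 °C
Reagents that add atoms: triethylsilyl trifluoromethanesulfonate, CC[Si](CC)(CC)OS(=O)(=O)C(F)(F)F
Why: Exhaustive silylation with a silyl triflate and a hindered base needs no site selectivity, and covering tertiary O1 as well leaves no free hydroxyl beside a PMB ether, which rules out p-methoxybenzylidene acetal formation in step 11.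

Step 11
Reactants: 21 tris-silyl bis-PMB ether
Product: 22 (1S,2S,3R,4S)-1-(hydroxymethyl)-1,2,4-tris(triethylsilyloxy)cyclohex-5-en-3-ol
Conditions: DDQ, CH2Cl2/pH 7 phosphate buffer 10:1, 0 °C → rt
Reagents that add atoms: none
Why: Oxidative PMB cleavage (benzylic hydride abstraction by DDQ, then hydrolysis of the oxocarbenium ion) is selective for the two electron-rich benzyl ethers, while the silyl ethers and the isolated ring alkene should be inert in the buffered two-phase medium.

Step 12
Reactants: 22 3,7-diol; 23 benzoyl chloride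
Product: 24 (1S,2S,3R,4S)-3,7-di-O-benzoyl-1,2,4-tris-O-(triethylsilyl)cyclohexene
Conditions: BzCl, pyridine, DMAP (cat.), 0 → 40 °C
Reagents that add atoms: benzoyl chloride, O=C(Cl)c1ccccc1
Why: DMAP-catalysed acylation of the only two free hydroxyls, primary O7 and secondary O3, so the site selectivity is guaranteed by the protecting-group pattern.

Step 13
Reactants: 24 dibenzoate tris-silyl ether
Product: 25 1α-benzoyloxymethyl-3α-benzoyloxycyclohex-5-ene-1β,2β,4β-triol
Conditions: HF·pyridine, pyridine, THF, 0 °C → rt
Reagents that add atoms: none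
Why: Fluoride-driven desilylation in a buffered, mildly acidic medium removes all three triethylsilyl groups, and the absence of alkoxide or naked fluoride avoids benzoate migration from O3 to O2 or O4 and from O7 to O1.

Compound list
1 | 1,2:5,6-di-O-isopropylidene-α-D-glucofuranose | CC1(C)O[C@H]2O[C@H]([C@H]3COC(C)(C)O3)[C@H](O)[C@H]2O1 | starting material
2 | 4-methoxybenzyl chloride | COc1ccc(CCl)cc1 | starting material
3 | 1,2:5,6-di-O-isopropylidene-3-O-(4-methoxybenzyl)-α-D-glucofuranose | CC1(C)O[C@H]2O[C@H]([C@H]3COC(C)(C)O3)[C@H](OCc3ccc(OC)cc3)[C@H]2O1 | intermediate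
4 | 1,2-O-isopropylidene-3-O-(4-methoxybenzyl)-α-D-glucofuranose (5,6-diol, not isolated) | CC1(C)O[C@H]2O[C@H]([C@H](O)CO)[C@H](OCc3ccc(OC)cc3)[C@H]2O1 | intermediate
5 | 1,2-O-isopropylidene-3-O-(4-methoxybenzyl)-α-D-xylo-pentodialdo-1,4-furanose | CC1(C)O[C@H]2O[C@H](C=O)[C@H](OCc3ccc(OC)cc3)[C@H]2O1 | intermediate
6 | vinylmagnesium bromide | C=C[Mg]Br | starting material
7 | 6,7-dideoxy-1,2-O-isopropylidene-3-O-(4-methoxybenzyl)-hept-6-eno-1,4-furanose, C5 epimer mixture | CC1(C)O[C@H]2O[C@H](C(O)C=C)[C@H](OCc3ccc(OC)cc3)[C@H]2O1 | intermediate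
8 | 6,7-dideoxy-1,2-O-isopropylidene-3-O-(4-methoxybenzyl)-α-D-xylo-hept-6-eno-1,4-furanos-5-ulose | CC1(C)O[C@H]2O[C@H](C(=O)C=C)[C@H](OCc3ccc(OC)cc3)[C@H]2O1 | intermediate
9 | 4-methoxybenzyl alcohol | COc1ccc(CO)cc1 | starting material
10 | tributyl(iodomethyl)stannane | CCCC[Sn](CI)(CCCC)CCCC | starting material
11 | tributyl{[(4-methoxybenzyl)oxy]methyl}stannane | CCCC[Sn](CCCC)(CCCC)COCc1ccc(OC)cc1 | intermediate
12 | {[(4-methoxybenzyl)oxy]methyl}lithium (not isolated) | [Li]COCc1ccc(OC)cc1 | intermediate
13 | {[(4-methoxybenzyl)oxy]methyl}magnesium bromide (not isolated) | Br[Mg]COCc1ccc(OC)cc1 | intermediate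
14 | (5S)-6,7-dideoxy-1,2-O-isopropylidene-3-O-(4-methoxybenzyl)-5-C-{[(4-methoxybenzyl)oxy]methyl}-α-D-gluco-hept-6-eno-1,4-furanose | CC1(C)O[C@H]2O[C@H]([C@](O)(C=C)COCc3ccc(OC)cc3)[C@H](OCc3ccc(OC)cc3)[C@H]2O1 | intermediate
15 | (5S)-6,7-dideoxy-3-O-(4-methoxybenzyl)-5-C-{[(4-methoxybenzyl)oxy]methyl}-D-gluco-hept-6-eno-1,4-furanose, anomer mixture | OC1O[C@H]([C@](O)(C=C)COCc2ccc(OC)cc2)[C@H](OCc2ccc(OC)cc2)[C@H]1O | intermediate
16 | methyltriphenylphosphonium bromide | C[P+](c1ccccc1)(c1ccccc1)c1ccccc1.[Br-] | starting material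
17 | methylenetriphenylphosphorane (not isolated) | C=P(c1ccccc1)(c1ccccc1)c1ccccc1 | intermediate
18 | (3S,4S,5R,6S)-5-[(4-methoxybenzyl)oxy]-3-{[(4-methoxybenzyl)oxy]methyl}octa-1,7-diene-3,4,6-triol | C=C[C@](O)(COCc1ccc(OC)cc1)[C@@H](O)[C@H](OCc1ccc(OC)cc1)[C@@H](O)C=C | intermediate
19 | (1S,2S,3R,4S)-3-[(4-methoxybenzyl)oxy]-1-{[(4-methoxybenzyl)oxy]methyl}cyclohex-5-ene-1,2,4-triol | COc1ccc(COC[C@@]2(O)C=C[C@H](O)[C@@H](OCc3ccc(OC)cc3)[C@@H]2O)cc1 | intermediate
20 | triethylsilyl trifluoromethanesulfonate | CC[Si](CC)(CC)OS(=O)(=O)C(F)(F)F | starting material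
21 | 1,2,4-tris-O-triethylsilyl ether of 19 | COc1ccc(COC[C@@]2(O[Si](CC)(CC)CC)C=C[C@H](O[Si](CC)(CC)CC)[C@@H](OCc3ccc(OC)cc3)[C@@H]2O[Si](CC)(CC)CC)cc1 | intermediate
22 | (1S,2S,3R,4S)-1-(hydroxymethyl)-1,2,4-tris(triethylsilyloxy)cyclohex-5-en-3-ol | OC[C@@]1(O[Si](CC)(CC)CC)C=C[C@H](O[Si](CC)(CC)CC)[C@@H](O)[C@@H]1O[Si](CC)(CC)CC | intermediate
23 | benzoyl chloride | O=C(Cl)c1ccccc1 | starting material
24 | 3,7-di-O-benzoyl-1,2,4-tris-O-triethylsilyl derivative | O=C(OC[C@@]1(O[Si](CC)(CC)CC)C=C[C@H](O[Si](CC)(CC)CC)[C@@H](OC(=O)c2ccccc2)[C@@H]1O[Si](CC)(CC)CC)c1ccccc1 | intermediate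
25 | 1α-benzoyloxymethyl-3α-benzoyloxycyclohex-5-ene-1β,2β,4β-triol, (1S,2S,3R,4S) | O=C(OC[C@@]1(O)C=C[C@H](O)[C@@H](OC(=O)c2ccccc2)[C@@H]1O)c1ccccc1 | target

Total step count: 13 (12 in the main line plus step 5 for reagent 11).
Longest linear sequence: 12 steps, from 1 to 25 through steps 1–4 and 6–13.

Steps most likely to fail

**Step 6.**
- Incomplete lithium-to-magnesium exchange would leave a poorly chelating nucleophile and erode facial selectivity at C1.
- Conjugate addition to the vinyl ketone, [1,2]-Wittig rearrangement of the carbanion, or base-induced β-elimination across sugar C3–C4 could also consume material.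
- The fallback sets out from 8 and uses a preformed hydroxymethyl-anion equivalent instead of an alkoxymethyl metal.
- Chloromethyl(isopropoxy)dimethylsilane and Mg turnings in THF give [(isopropoxydimethylsilyl)methyl]magnesium chloride F1.
- F1 adds to 8 in Et2O/THF at low temperature through the same five-membered Mg chelate to give the silylmethyl carbinol F2.
- Tamao oxidation (H2O2, KF, KHCO3, THF/MeOH) converts the C–Si bond into C–OH and gives the 5-C-hydroxymethyl diol F3.
- Stannylene-directed etherification of the primary oxygen (Bu2SnO, toluene, reflux; then 2, CsF, DMF) comes back to the route at 14.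

**Step 9.**
- Ru–H species from catalyst decay may isomerise the C4 allylic alcohol.
- The triol may sequester the catalyst.
- Slow engagement of the vinyl group on the fully substituted C1 may let dimerisation through the C4 vinyl group win.
- The fallback sets out from 18 and closes the ring on a substrate whose secondary carbinols are masked.
- TESCl, imidazole, DMF, rt silylates O2 and O4 only and gives the 2,4-bis-O-triethylsilyl diene F4, which keeps the tertiary O1–H free at the hindered terminus.
- Ring closure with RuCl2(=CHPh)(PCy3)(H2IMes) in toluene at 80 °C gives the 2,4-bis-O-triethylsilyl cyclohexene F5.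
- TESOTf and 2,6-lutidine cap O1, and the sequence comes back to the route at 21, bypassing 19.

**Step 8.**
- The strongly basic ylide may cause β-elimination of the O3 ether or epimerisation at C4 in the open-chain aldehyde.
- The poly-alkoxide of the lactol may open too sluggishly.
- The fallback sets out from 15 and replaces the Wittig reaction with a two-stage Peterson olefination.
- Excess commercial (trimethylsilyl)methylmagnesium chloride in THF adds to the aldehyde tautomer to give the open-chain β-hydroxysilane tetraol F6, an inconsequential mixture at the new carbinol.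
- KH in THF then triggers elimination of the β-oxidosilane, and the sequence comes back to the route at 18.

Further compounds
F1 | step 6 | [(isopropoxydimethylsilyl)methyl]magnesium chloride | CC(C)O[Si](C)(C)C[Mg]Cl
F2 | step 6 | 6,7-dideoxy-1,2-O-isopropylidene-5-C-[(isopropoxydimethylsilyl)methyl]-3-O-(4-methoxybenzyl)-α-D-gluco-hept-6-eno-1,4-furanose (same spatial arrangement at C5 as 14) | CC1(C)O[C@H]2O[C@H]([C@](O)(C=C)C[Si](C)(C)OC(C)C)[C@H](OCc3ccc(OC)cc3)[C@H]2O1
F3 | step 6 | (5S)-6,7-dideoxy-5-C-(hydroxymethyl)-1,2-O-isopropylidene-3-O-(4-methoxybenzyl)-α-D-gluco-hept-6-eno-1,4-furanose | CC1(C)O[C@H]2O[C@H]([C@](O)(C=C)CO)[C@H](OCc3ccc(OC)cc3)[C@H]2O1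
F4 | step 9 | 2,4-bis-O-triethylsilyl ether of diene 18 | C=C[C@](O)(COCc1ccc(OC)cc1)[C@@H](O[Si](CC)(CC)CC)[C@H](OCc1ccc(OC)cc1)[C@@H](O[Si](CC)(CC)CC)C=C
F5 | step 9 | 2,4-bis-O-triethylsilyl ether of cyclohexenetriol 19 | COc1ccc(COC[C@@]2(O)C=C[C@H](O[Si](CC)(CC)CC)[C@@H](OCc3ccc(OC)cc3)[C@@H]2O[Si](CC)(CC)CC)cc1
F6 | step 8 | open-chain β-hydroxysilane tetraol from 15 (epimers at the new carbinol) | C=C[C@](O)(COCc1ccc(OC)cc1)[C@@H](O)[C@H](OCc1ccc(OC)cc1)[C@@H](O)C(O)C[Si](C)(C)C
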